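**Retrosynthetic overview**

1. CIML C ⇐ Z-selective semi-hydrogenation of the 22-membered cycloalkynoate, after removal of two PMB ethers.
2. Macrolactone (last ring formed) ⇐ ring closure at C2≡C3 of a but-2-ynoate/pent-3-ynyl diyne by alkyne metathesis; the ring closes in a [2+2] cycloaddition to a molybdacyclobutadiene, followed by cycloreversion. The ester comes from a Mitsunobu inversion at C21.
3. trans-6,7-Oxirane (formed second) ⇐ threo-6,7-diol by orthoester/bromo acetate double inversion; the diol is carried as an acetonide.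
4. C4–C9 with all four stereocentres ⇐ 1,2:5,6-dianhydro-3,4-O-isopropylidene-L-iditol (its two oxiranes are the first rings formed; made from D-mannitol acetonide with inversion at C2/C5), opened first by the C10–C22 Grignard reagent, then by propynyllithium.
5. C21 ⇐ (S)-propylene oxide and 1-bromo-10-chlorodecane.

Assumption: locants are those of the target (C1 lactone carbonyl, C22 methyl); open-chain intermediates are named as docos-2-ynes, whose C3–C22 are C3–C22 of the target, and 1-bromo-10-chlorodecane and the Mo alkylidyne precatalyst are taken as commercial.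

**Route**

Step 1
Reactants: 1 3,4-O-isopropylidene-D-mannitol
Product: 3 1,6-di-O-benzoyl-3,4-O-isopropylidene-2,5-di-O-methanesulfonyl-D-mannitol, via dibenzoate 2 (not isolated)
Conditions: BzCl (2.05 equiv), pyridine, CH2Cl2, −40 → −10 °C; then MsCl (3 equiv), 0 °C → rt
Reagents that add atoms: benzoyl chloride O=C(Cl)c1ccccc1; methanesulfonyl chloride CS(=O)(=O)Cl
Why: Selective acylation of the two primary hydroxyls at low temperature, then sulfonylation of the two secondary ones in the same flask; no stereocentre is touched.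

Step 2
Reactants: 3 1,6-di-O-benzoyl-3,4-O-isopropylidene-2,5-di-O-methanesulfonyl-D-mannitol
Product: 5 1,2:5,6-dianhydro-3,4-O-isopropylidene-L-iditol, via diol dimesylate 4 (not isolated)
Conditions: K2CO3 (4 equiv), MeOH, 0 °C → rt
Reagents that add atoms: none
Why: Methanolysis of the benzoates frees the primary alkoxides, which displace the neighbouring mesylates (intramolecular Williamson/SN2 epoxide closure) with inversion at C2 and C5, turning D-manno into L-ido.

Step 3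
Reactants: 6 1-bromo-10-chlorodecane; 7 (S)-propylene oxide
Product: 9 (S)-13-chlorotridecan-2-ol, via Grignard reagent 8 (not isolated)
Conditions: Mg, THF, rt; then CuI (5 mol %), 7, −30 → 0 °C; aq. NH4Cl
Reagents that add atoms: none
Why: Mg inserts only into the C–Br bond and the copper-catalysed Grignard opening of the epoxide occurs at its CH2 end, so the bought stereocentre (future C21) is untouched.

Step 4
Reactants: 9 (S)-13-chlorotridecan-2-ol
Product: 10 (S)-2-(tert-butyldimethylsilyloxy)-13-chlorotridecane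
Conditions: TBSCl, imidazole, DMF, rt
Reagents that add atoms: tert-butyldimethylsilyl chloride CC(C)(C)[Si](C)(C)Cl
Why: Standard silylation of the secondary alcohol so that the chloride end can be turned into a Grignard reagent.

Step 5
Reactants: 10 (S)-2-(tert-butyldimethylsilyloxy)-13-chlorotridecane; 5 1,2:5,6-dianhydro-3,4-O-isopropylidene-L-iditol
Product: 12 (1S,14S)-14-(tert-butyldimethylsilyloxy)-1-[(4R,5R)-2,2-dimethyl-5-[(2S)-oxiran-2-yl]-1,3-dioxolan-4-yl]pentadecan-1-ol, via Grignard reagent 11 (not isolated)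
Conditions: Mg (I2-activated), THF, reflux; added slowly to 5 (2.5 equiv, excess recovered), CuI (10 mol %), THF, −40 → −20 °C; aq. NH4Cl
Reagents that add atoms: none
Why: Copper-catalysed Grignard (SN2) opening of one of the two homotopic terminal epoxides at its CH2 forms C9–C10; the C2 symmetry of 5 makes the mono-adduct a single isomer and no stereocentre is touched.

Step 6
Reactants: 12 epoxy alcohol (as named in step 5)
Product: 13 (5S,6R,7R,8S,21S)-21-(tert-butyldimethylsilyloxy)-6,7-O-isopropylidenedocos-2-yne-5,8-diol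
Conditions: propyne (3 equiv), n-BuLi (3 equiv), THF, −78 °C; BF3·OEt2 (3 equiv); then 12, −78 °C; aq. NH4Cl
Reagents that add atoms: propyne CC#C
Why: Yamaguchi–Hirao alkynylation, in which the alkynyllithium/BF3 pair opens the remaining terminal epoxide at C4 (SN2), leaving C5 unchanged.

Step 7
Reactants: 13 (5S,6R,7R,8S,21S)-21-(tert-butyldimethylsilyloxy)-6,7-O-isopropylidenedocos-2-yne-5,8-diol
Product: 14 (5S,6R,7R,8S,21S)-21-(tert-butyldimethylsilyloxy)-6,7-O-isopropylidene-5,8-bis(4-methoxybenzyloxy)docos-2-yne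
Conditions: NaH (2.6 equiv), PMBCl (2.6 equiv), n-Bu4NI (cat.), DMF, 0 °C → rt
Reagents that add atoms: 4-methoxybenzyl chloride COc1ccc(CCl)cc1
Why: Williamson etherification of both secondary alkoxides gives acid-stable, oxidatively removable ethers at O5 and O8.

Step 8
Reactants: 14 (5S,6R,7R,8S,21S)-21-(tert-butyldimethylsilyloxy)-6,7-O-isopropylidene-5,8-bis(4-methoxybenzyloxy)docos-2-yne
Product: 15 (5S,6S,7S,8S,21S)-5,8-bis(4-methoxybenzyloxy)docos-2-yne-6,7,21-triol
Conditions: AcOH/H2O/THF (3:1:1), 55 °C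
Reagents that add atoms: none
Why: Aqueous acid hydrolyses the isopropylidene acetal and the silyl ether while PMB ethers survive; the geometry is unchanged (the 6,7 descriptors change only through CIP priorities).

Step 9
Reactants: 15 (5S,6S,7S,8S,21S)-5,8-bis(4-methoxybenzyloxy)docos-2-yne-6,7,21-triol
Product: 18 (5S,6R,7R,8S,21S)-6,7-epoxy-5,8-bis(4-methoxybenzyloxy)docos-2-yn-21-ol, via cyclic orthoacetate 16 (not isolated), via bromo acetate 17 (not isolated)
Conditions: MeC(OMe)3 (4 equiv), PPTS (cat.), CH2Cl2, rt, evaporate; AcBr (2.5 equiv), CH2Cl2, 0 °C, evaporate; K2CO3 (5 equiv), MeOH, rt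
Reagents that add atoms: none
Why: Kolb–Sharpless one-pot diol-to-epoxide conversion, in which bromide opens the acetoxonium ion with inversion and the alkoxide freed by methanolysis displaces bromide with a second inversion, so the threo diol gives the trans-(6R,7R)-epoxide with net retention; the C21 hydroxyl passes through its acetate and is set free again.

Step 10
Reactants: 18 (5S,6R,7R,8S,21S)-6,7-epoxy-5,8-bis(4-methoxybenzyloxy)docos-2-yn-21-ol
Product: 19 (5S,6R,7R,8S,21R)-6,7-epoxy-5,8-bis(4-methoxybenzyloxy)docos-2-yn-21-yl but-2-ynoate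
Conditions: but-2-ynoic acid (1.5 equiv), PPh3, DIAD, toluene, 0 °C → rt
Reagents that add atoms: but-2-ynoic acid CC#CC(=O)O
Why: Mitsunobu esterification is an SN2 reaction at C21 and inverts the (S)-carbinol to the (R)-ester of the target.

Step 11
Reactants: 19 (5S,6R,7R,8S,21R)-6,7-epoxy-5,8-bis(4-methoxybenzyloxy)docos-2-yn-21-yl but-2-ynoate
Product: 20 (5S,6R,7R,8S,21R)-6,7-epoxy-5,8-bis(4-methoxybenzyloxy)docos-2-yn-21-olide
Conditions: [Mo(≡C-C6H4-4-OMe)(OSiPh3)3] (15 mol %), MS 5 Å, toluene (2 mM), 80 °C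
Reagents that add atoms: none
Why: Ring-closing alkyne metathesis, in which the Mo alkylidyne and the two methyl-capped alkynes pass through metallacyclobutadienes formed by [2+2] cycloaddition and opened by cycloreversion, closes the 22-membered ring at C2≡C3 with loss of but-2-yne; no stereocentre is involved.

Step 12
Reactants: 20 (5S,6R,7R,8S,21R)-6,7-epoxy-5,8-bis(4-methoxybenzyloxy)docos-2-yn-21-olide
Product: 21 (5S,6R,7R,8S,21R)-6,7-epoxy-5,8-dihydroxydocos-2-yn-21-olide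
Conditions: DDQ (3 equiv), CH2Cl2/pH 7 buffer (10:1), 0 °C → rt
Reagents that add atoms: none
Why: Oxidative PMB cleavage (benzylic hydride abstraction, then hydrolysis) under near-neutral conditions spares the epoxide and the ynoate, which cannot lactonise onto O5.

Step 13
Reactants: 21 (5S,6R,7R,8S,21R)-6,7-epoxy-5,8-dihydroxydocos-2-yn-21-olide
Product: 22 CIML C, (2Z,5S,6R,7R,8S,21R)-6,7-epoxy-5,8-dihydroxydocos-2-en-21-olide
Conditions: H2 (1 atm), Lindlar catalyst (Pd/CaCO3/Pb), quinoline, EtOAc, rt, stopped at 1 equiv H2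
Reagents that add atoms: none
Why: Lindlar semi-hydrogenation delivers H2 syn on the poisoned Pd surface and gives the (2Z)-enoate under neutral conditions, leaving the epoxide and all stereocentres untouched.

**Compound list**

1 | 3,4-O-isopropylidene-D-mannitol | OC[C@@H](O)[C@H]1OC(C)(C)O[C@@H]1[C@H](O)CO | starting material
2 | 1,6-di-O-benzoyl-3,4-O-isopropylidene-D-mannitol | O=C(OC[C@@H](O)[C@H]2OC(C)(C)O[C@@H]2[C@H](O)COC(=O)c3ccccc3)c1ccccc1 | intermediate
3 | 1,6-di-O-benzoyl-3,4-O-isopropylidene-2,5-di-O-methanesulfonyl-D-mannitol | O=C(OC[C@@H](OS(C)(=O)=O)[C@H]2OC(C)(C)O[C@@H]2[C@H](OS(C)(=O)=O)COC(=O)c3ccccc3)c1ccccc1 | intermediate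
4 | 3,4-O-isopropylidene-2,5-di-O-methanesulfonyl-D-mannitol (formed as its 1,6-dialkoxide) | OC[C@@H](OS(C)(=O)=O)[C@H]1OC(C)(C)O[C@@H]1[C@H](OS(C)(=O)=O)CO | intermediate
5 | 1,2:5,6-dianhydro-3,4-O-isopropylidene-L-iditol, (4R,5R)-2,2-dimethyl-4,5-bis[(2S)-oxiran-2-yl]-1,3-dioxolane | C1O[C@@H]1[C@H]2OC(C)(C)O[C@@H]2[C@@H]3CO3 | intermediate
6 | 1-bromo-10-chlorodecane | ClCCCCCCCCCCBr | starting material
7 | (S)-propylene oxide, (S)-2-methyloxirane | C[C@H]1CO1 | starting material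
8 | (10-chlorodecyl)magnesium bromide | ClCCCCCCCCCC[Mg]Br | intermediate
9 | (S)-13-chlorotridecan-2-ol | C[C@H](O)CCCCCCCCCCCCl | intermediate
10 | (S)-2-(tert-butyldimethylsilyloxy)-13-chlorotridecane | C[C@H](O[Si](C)(C)C(C)(C)C)CCCCCCCCCCCCl | intermediate
11 | [(12S)-12-(tert-butyldimethylsilyloxy)tridecyl]magnesium chloride | C[C@H](O[Si](C)(C)C(C)(C)C)CCCCCCCCCCC[Mg]Cl | intermediate
12 | (1S,14S)-14-(tert-butyldimethylsilyloxy)-1-[(4R,5R)-2,2-dimethyl-5-[(2S)-oxiran-2-yl]-1,3-dioxolan-4-yl]pentadecan-1-ol | C[C@H](O[Si](C)(C)C(C)(C)C)CCCCCCCCCCCC[C@H](O)[C@H]1OC(C)(C)O[C@@H]1[C@@H]2CO2 | intermediate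
13 | (5S,6R,7R,8S,21S)-21-(tert-butyldimethylsilyloxy)-6,7-O-isopropylidenedocos-2-yne-5,8-diol | C[C@H](O[Si](C)(C)C(C)(C)C)CCCCCCCCCCCC[C@H](O)[C@H]1OC(C)(C)O[C@@H]1[C@@H](O)CC#CC | intermediate
14 | (5S,6R,7R,8S,21S)-21-(tert-butyldimethylsilyloxy)-6,7-O-isopropylidene-5,8-bis(4-methoxybenzyloxy)docos-2-yne | C[C@H](O[Si](C)(C)C(C)(C)C)CCCCCCCCCCCC[C@H](OCc1ccc(OC)cc1)[C@H]2OC(C)(C)O[C@@H]2[C@@H](OCc3ccc(OC)cc3)CC#CC | intermediate
15 | (5S,6S,7S,8S,21S)-5,8-bis(4-methoxybenzyloxy)docos-2-yne-6,7,21-triol (L-ido array as in 14) | C[C@H](O)CCCCCCCCCCCC[C@H](OCc1ccc(OC)cc1)[C@@H](O)[C@H](O)[C@@H](OCc2ccc(OC)cc2)CC#CC | intermediate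
16 | 6,7-cyclic orthoacetate of 15 (2-methoxy-2-methyl-1,3-dioxolane across O6/O7, O21 as 1,1-dimethoxyethyl orthoester; 5S,6R,7R,8S,21S; orthoester carbon unassigned) | C[C@H](OC(C)(OC)OC)CCCCCCCCCCCC[C@H](OCc1ccc(OC)cc1)[C@H]2OC(C)(OC)O[C@@H]2[C@@H](OCc3ccc(OC)cc3)CC#CC | intermediate
17 | (5S,6S,7R,8S,21S)-6-bromo-5,8-bis(4-methoxybenzyloxy)docos-2-yne-7,21-diyl diacetate (the 7-bromo-6-acetoxy regioisomer forms as well and gives the same epoxide) | C[C@H](OC(C)=O)CCCCCCCCCCCC[C@H](OCc1ccc(OC)cc1)[C@@H](OC(C)=O)[C@@H](Br)[C@@H](OCc2ccc(OC)cc2)CC#CC | intermediate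
18 | (5S,6R,7R,8S,21S)-6,7-epoxy-5,8-bis(4-methoxybenzyloxy)docos-2-yn-21-ol | C[C@H](O)CCCCCCCCCCCC[C@H](OCc1ccc(OC)cc1)[C@H]2O[C@@H]2[C@@H](OCc3ccc(OC)cc3)CC#CC | intermediate
19 | (5S,6R,7R,8S,21R)-6,7-epoxy-5,8-bis(4-methoxybenzyloxy)docos-2-yn-21-yl but-2-ynoate | C[C@@H](OC(=O)C#CC)CCCCCCCCCCCC[C@H](OCc1ccc(OC)cc1)[C@H]2O[C@@H]2[C@@H](OCc3ccc(OC)cc3)CC#CC | intermediate
20 | (5S,6R,7R,8S,21R)-6,7-epoxy-5,8-bis(4-methoxybenzyloxy)docos-2-yn-21-olide | C[C@@H]1CCCCCCCCCCCC[C@H](OCc2ccc(OC)cc2)[C@H]3O[C@@H]3[C@@H](OCc4ccc(OC)cc4)CC#CC(=O)O1 | intermediate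
21 | (5S,6R,7R,8S,21R)-6,7-epoxy-5,8-dihydroxydocos-2-yn-21-olide | C[C@@H]1CCCCCCCCCCCC[C@H](O)[C@H]2O[C@@H]2[C@@H](O)CC#CC(=O)O1 | intermediate
22 | CIML C, (2Z,5S,6R,7R,8S,21R)-6,7-epoxy-5,8-dihydroxydocos-2-en-21-olide | C[C@@H]1CCCCCCCCCCCC[C@H](O)[C@H]2O[C@@H]2[C@@H](O)C/C=C\C(=O)O1 | target

**Step count and risks**

Total step count: 13. Longest linear sequence: 11 steps (steps 1, 2, 5–13 from 1; equally steps 3, 4, 5–13 from 6).

The three steps most likely to fail are steps 5, 9 and 11.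

Step 5 (statistical mono-opening of the bis-epoxide by the valuable chain Grignard). If double addition or poor conversion dominates, the order of the two C–C bond formations is reversed, so that the statistical step uses the cheap C3 nucleophile. The fallback sets out from 5: 1-propynyllithium/BF3·OEt2 (1 equiv, with 5 in threefold excess, THF, −78 °C) gives the mono-adduct (1S)-1-[(4R,5R)-2,2-dimethyl-5-[(2S)-oxiran-2-yl]-1,3-dioxolan-4-yl]pent-3-yn-1-ol F1. Its hydroxyl is deprotonated with MeMgCl, and Grignard reagent 11 with catalytic CuI then opens the one remaining epoxide at C9. This gives diol 13, where the route continues.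

Step 9 (one-pot epoxide formation on a triol that carries a free remote hydroxyl and two PMB ethers). If the free C21 hydroxyl or acid released from it spoils the sequence, deprotection and epoxide formation are taken apart. The fallback sets out from 14: CeCl3·7H2O/oxalic acid in MeCN removes only the acetonide and gives the silyl-protected 6,7-diol F2. The orthoester/bromide sequence then runs on a substrate with no third hydroxyl, through the cyclic orthoacetate F3 and the bromo acetate F4, to the silyl-protected epoxide F5. TBAF in THF removes the silyl ether and returns to the route at 18.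

Step 11 (alkyne metathesis on a conjugated ynoate in the presence of an epoxide, at high dilution). If the ynoate does not metathesise or only oligomers form, the ring is closed at the ester bond instead. The fallback sets out from 12: lithium (trimethylsilyl)acetylide/BF3·OEt2 gives the silyl-capped alkyne diol F6. PMB trichloroacetimidate with catalytic La(OTf)3 gives the bis-PMB ether F7, and aqueous acetic acid gives the triol F8. The orthoester/bromide sequence of step 9 leads through the cyclic orthoacetate F9 and the bromo acetate F10 to the terminal-alkyne epoxy alcohol F11, since K2CO3/MeOH also cleaves the C–Si bond. n-BuLi (2.2 equiv) followed by CO2 gives the hydroxy ynoic acid F12. Mitsunobu macrolactonisation (PPh3, DIAD, toluene, 2 mM) closes the ring with inversion at C21 and returns to the route at 20.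

**Further compounds**

F1 | step 5 | (1S)-1-[(4R,5R)-2,2-dimethyl-5-[(2S)-oxiran-2-yl]-1,3-dioxolan-4-yl]pent-3-yn-1-ol | C1O[C@@H]1[C@H]2OC(C)(C)O[C@@H]2[C@@H](O)CC#CC
F2 | step 9 | (5S,6S,7S,8S,21S)-21-(tert-butyldimethylsilyloxy)-5,8-bis(4-methoxybenzyloxy)docos-2-yne-6,7-diol | C[C@H](O[Si](C)(C)C(C)(C)C)CCCCCCCCCCCC[C@H](OCc1ccc(OC)cc1)[C@@H](O)[C@H](O)[C@@H](OCc2ccc(OC)cc2)CC#CC
F3 | step 9 | 6,7-cyclic orthoacetate (2-methoxy-2-methyl-1,3-dioxolane) of F2 | C[C@H](O[Si](C)(C)C(C)(C)C)CCCCCCCCCCCC[C@H](OCc1ccc(OC)cc1)[C@H]2OC(C)(OC)O[C@@H]2[C@@H](OCc3ccc(OC)cc3)CC#CC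
F4 | step 9 | (5S,6S,7R,8S,21S)-6-bromo-21-(tert-butyldimethylsilyloxy)-5,8-bis(4-methoxybenzyloxy)docos-2-yn-7-yl acetate | C[C@H](O[Si](C)(C)C(C)(C)C)CCCCCCCCCCCC[C@H](OCc1ccc(OC)cc1)[C@@H](OC(C)=O)[C@@H](Br)[C@@H](OCc2ccc(OC)cc2)CC#CC
F5 | step 9 | (5S,6R,7R,8S,21S)-21-(tert-butyldimethylsilyloxy)-6,7-epoxy-5,8-bis(4-methoxybenzyloxy)docos-2-yne | C[C@H](O[Si](C)(C)C(C)(C)C)CCCCCCCCCCCC[C@H](OCc1ccc(OC)cc1)[C@H]2O[C@@H]2[C@@H](OCc3ccc(OC)cc3)CC#CC
F6 | step 11 | analogue of 13 with the alkyne capped by SiMe3 instead of CH3 (5,8-diol, 6,7-acetonide, 21-OTBS; target locants 5S,6R,7R,8S,21S) | C[C@H](O[Si](C)(C)C(C)(C)C)CCCCCCCCCCCC[C@H](O)[C@H]1OC(C)(C)O[C@@H]1[C@@H](O)CC#C[Si](C)(C)C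
F7 | step 11 | 5,8-bis(4-methoxybenzyl) ether of F6 | C[C@H](O[Si](C)(C)C(C)(C)C)CCCCCCCCCCCC[C@H](OCc1ccc(OC)cc1)[C@H]2OC(C)(C)O[C@@H]2[C@@H](OCc3ccc(OC)cc3)CC#C[Si](C)(C)C
F8 | step 11 | analogue of 15 with the alkyne capped by SiMe3 (6,7,21-triol, 5,8-bis-PMB ether) | C[C@H](O)CCCCCCCCCCCC[C@H](OCc1ccc(OC)cc1)[C@@H](O)[C@H](O)[C@@H](OCc2ccc(OC)cc2)CC#C[Si](C)(C)C
F9 | step 11 | 6,7-cyclic orthoacetate of F8 with O21 as 1,1-dimethoxyethyl orthoester | C[C@H](OC(C)(OC)OC)CCCCCCCCCCCC[C@H](OCc1ccc(OC)cc1)[C@H]2OC(C)(OC)O[C@@H]2[C@@H](OCc3ccc(OC)cc3)CC#C[Si](C)(C)C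
F10 | step 11 | analogue of 17 with the alkyne capped by SiMe3 (6-bromo-7,21-diacetate) | C[C@H](OC(C)=O)CCCCCCCCCCCC[C@H](OCc1ccc(OC)cc1)[C@@H](OC(C)=O)[C@@H](Br)[C@@H](OCc2ccc(OC)cc2)CC#C[Si](C)(C)C
F11 | step 11 | analogue of 18 with a terminal alkyne (C≡C–H) in place of the methyl-capped one | C[C@H](O)CCCCCCCCCCCC[C@H](OCc1ccc(OC)cc1)[C@H]2O[C@@H]2[C@@H](OCc3ccc(OC)cc3)CC#C
F12 | step 11 | (5S,6R,7R,8S,21S)-6,7-epoxy-21-hydroxy-5,8-bis(4-methoxybenzyloxy)docos-2-ynoic acid | C[C@H](O)CCCCCCCCCCCC[C@H](OCc1ccc(OC)cc1)[C@H]2O[C@@H]2[C@@H](OCc3ccc(OC)cc3)CC#CC(=O)O
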